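The synthesis rests on cutting the unbranched henicosyl chain between C7′ and C8′ (counted from pyrrole C3). These are two plain CH2 groups that no heteroatom or π-system polarises. The key step exploits this featureless, stereocentre-free polymethylene chain. A nickel-hydride reductive hydroalkylation adds H to C6′ of a terminal alkene and the tetradecyl group of 1-iodotetradecane to C7′. One operation therefore forms the C7′–C8′ bond, erases both handles and delivers the unprotected target. Neither carbon enters as a nucleophile; the silane supplies the electrons. The precursor is methyl 3-(hept-6-enyl)-1H-pyrrole-2-carboxylate, made by Negishi coupling at C3 of the 3-bromopyrrole ester.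

Key step: step 3

Remark on the chemistry: the target has no stereocentre and is achiral, so no enantiocontrol is needed. Chain atoms are numbered C1′ (attached to pyrrole C3) to C21′ (terminal methyl).

Step 1
Reactants: 1 7-bromohept-1-ene
Product: 2 hept-6-en-1-ylzinc bromide (LiCl-solubilised, decanted from excess zinc and kept as a titrated THF stock solution)
Conditions: Zn dust (1.5 equiv; activated with BrCH2CH2Br 5 mol %, TMSCl 2 mol %), LiCl (1.5 equiv), THF, 50 °C; titration with I2
Reagents that add atoms: zinc, [Zn]
Why: LiCl-promoted direct insertion of activated zinc into a primary alkyl bromide is a standard organozinc preparation, and the remote alkene should survive because 6-heptenyl radical cyclisation is slow.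

Step 2
Reactants: 2 hept-6-en-1-ylzinc bromide; 3 methyl 3-bromo-1H-pyrrole-2-carboxylate
Product: 4 methyl 3-(hept-6-en-1-yl)-1H-pyrrole-2-carboxylate
Conditions: Pd(OAc)2 (2 mol %), SPhos (4 mol %), 2 (2.2 equiv, slow addition), THF, 25 → 50 °C; aq. NH4Cl
Reagents that add atoms: none
Why: In this Negishi coupling, electron-rich biarylphosphine-ligated Pd(0) should insert into the C3–Br bond next to the ester, and the primary alkylzinc halide should transmetalate and couple faster than the weakly acidic N–H protonates it, as is known for halides bearing acidic N–H or O–H groups, while ester and terminal alkene are inert to the organozinc.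

Step 3
Reactants: 4 methyl 3-(hept-6-en-1-yl)-1H-pyrrole-2-carboxylate; 5 1-iodotetradecane
Product: 6 methyl 3-henicosyl-1H-pyrrole-2-carboxylate (target)
Conditions: NiBr2·diglyme (10 mol %), 4,4′-di-tert-butyl-2,2′-bipyridine (15 mol %), (EtO)2MeSiH (2.5 equiv), Na2CO3 (2 equiv), 5 (1.5 equiv), DMA, 30 °C; aqueous work-up
Reagents that add atoms: none
Why: Silane and carbonate should turn the bipyridine–nickel halide into a Ni–H that inserts the terminal C6′=C7′ alkene of 4 with nickel on the unhindered C7′; this primary alkylnickel abstracts iodine from 5, recaptures the tetradecyl radical and reductively eliminates the C7′–C8′ bond. The closest known reaction type is exactly this one, the nickel-catalysed reductive anti-Markovnikov hydroalkylation of unactivated terminal olefins with primary alkyl iodides. No ring is closed and no stereocentre is created. Cross-coupling over homocoupling is secured because the partners are activated by different elementary steps (hydrometalation for the alkene, halogen-atom abstraction for the iodide), so neither can take the other's role. Linear regiochemistry is secured by the monosubstituted alkene and the bipyridine ligand, which favour the primary alkylnickel and should couple it faster than it can chain-walk toward the ring. Chemoselectivity over N-alkylation rests on the weakly acidic pyrrole N–H next to the C2 ester staying protonated over suspended Na2CO3 at 30 °C, while ester and pyrrole ring are inert to Ni–H and silane.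

Compound list
1 | 7-bromohept-1-ene | C=CCCCCCBr | starting material
2 | hept-6-en-1-ylzinc bromide (THF solution, LiCl-solubilised) | C=CCCCCC[Zn]Br | intermediate
3 | methyl 3-bromo-1H-pyrrole-2-carboxylate | COC(=O)c1[nH]ccc1Br | starting material
4 | methyl 3-(hept-6-en-1-yl)-1H-pyrrole-2-carboxylate | C=CCCCCCc1cc[nH]c1C(=O)OC | intermediate
5 | 1-iodotetradecane | CCCCCCCCCCCCCCI | starting material
6 | methyl 3-henicosyl-1H-pyrrole-2-carboxylate (achiral) | CCCCCCCCCCCCCCCCCCCCCc1cc[nH]c1C(=O)OC | target

Total step count: 3. Longest linear sequence: 3 (1 → 2 → 4 → 6).

Steps most likely to fail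

1. Step 3 (key step).
- What may go wrong: slow background N-alkylation of the pyrrole by the iodide, hydrodehalogenation or homocoupling of the iodide outrunning alkene insertion, and chain walking of the alkylnickel that erodes linear selectivity.
- Fallback: it sets out from 4 and comes back at 6, forming the same C7′–C8′ bond by a two-electron boron route. Hydroboration of 4 with 9-BBN-H in THF at room temperature would give methyl 3-[7-(9-borabicyclo[3.3.1]nonan-9-yl)heptyl]-1H-pyrrole-2-carboxylate F1. This would be coupled in the same flask with commercial 1-bromotetradecane in an alkyl–alkyl Suzuki–Miyaura coupling (Pd(OAc)2, PCy3, K3PO4·H2O, THF, room temperature).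

2. Step 2.
- What may go wrong: protonolysis of the alkylzinc by the N–H outrunning the coupling, sluggish oxidative addition once the pyrrole is N-metalated, hydrodebromination, and palladium-hydride isomerisation of the terminal alkene.
- Fallback: it sets out from 1 and comes back at 4, building the ring around the chain instead of coupling onto it.
- Magnesium insertion into 1 would give hept-6-en-1-ylmagnesium bromide F2, and formylation with DMF would give oct-7-enal F3.
- A base-catalysed Henry reaction with nitromethane would give racemic 1-nitronon-8-en-2-ol F4, and acetylation (Ac2O, pyridine) would give racemic 1-nitronon-8-en-2-yl acetate F5.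
- With DBU (2.2 equiv) and methyl isocyanoacetate in THF, F5 would lose acetic acid to give (E)-1-nitronona-1,8-diene F6. This enters the Barton–Zard pyrrole synthesis: Michael addition at the alkyl-bearing carbon, closure of the nitronate carbon onto the isocyanide, loss of nitrite and tautomerisation. The product is 4, with the heptenyl chain at C3 and hydrogen at C4 and C5.

3. Step 1.
- What may go wrong: sluggish or incomplete insertion of zinc into the C–Br bond and Wurtz-type homocoupling, which would leave a reagent too dilute for the slow-addition protocol.
- Fallback: it sets out from 3 and comes back at 4, so that 1 and 2 are not needed. Commercial hepta-1,6-diene (excess, the surplus removed under vacuum) would be monohydroborated with 9-BBN-H to 9-(hept-6-en-1-yl)-9-borabicyclo[3.3.1]nonane F7. This would be joined to 3 by a B-alkyl Suzuki–Miyaura coupling (PdCl2(dppf), K3PO4, DMF/THF/H2O, 60 °C).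

Further compounds
F1 | step 3 | methyl 3-[7-(9-borabicyclo[3.3.1]nonan-9-yl)heptyl]-1H-pyrrole-2-carboxylate | COC(=O)c1[nH]ccc1CCCCCCCB1C2CCCC1CCC2
F2 | step 2 | hept-6-en-1-ylmagnesium bromide | C=CCCCCC[Mg]Br
F3 | step 2 | oct-7-enal | C=CCCCCCC=O
F4 | step 2 | 1-nitronon-8-en-2-ol (racemic) | C=CCCCCCC(O)C[N+](=O)[O-]
F5 | step 2 | 1-nitronon-8-en-2-yl acetate (racemic) | C=CCCCCCC(OC(C)=O)C[N+](=O)[O-]
F6 | step 2 | (E)-1-nitronona-1,8-diene | C=CCCCCC/C=C/[N+](=O)[O-]
F7 | step 1 | 9-(hept-6-en-1-yl)-9-borabicyclo[3.3.1]nonane | C=CCCCCCB1C2CCCC1CCC2
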